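Do not set a tank's residence time beside a flask's clock as if both meant the same exposure.

| setting | summer | noon | ash | alder | elm |
|---|---|---|---|---|---|
| substrate | 0.40 M | 0.60 M | 0.40 M | 0.40 M | 0.40 M |
| remark | run made earlier | run made earlier | one stirred flow tank at steady state, fed with the mixture as stated, mean residence time 5.0 min | one stirred flow tank at steady state, fed with the mixture as stated, mean residence time 25.0 min | a closed flask charged with all of it at once and left for 5.0 min |
| time |  |  |  |  | 5.0 min |
summer run (percent of the substrate charged)

| time / min | target / % | isomer of the product / % |
|---|---|---|
| 0.833 | 9 | 1 |
| 1.50 | 10 | 1 |
| 2.50 | 15 | 1 |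
| 3.00 | 19 | 5 |

noon run (percent of the substrate charged)

| time / s | target / % | isomer of the product / % |
|---|---|---|
| 15.0 | 2 | 0 |
| 30.0 | 6 | 1 |
| 50.0 | 7 | 2 |
| 60.0 | 8 | 0 |

(standard deviation of a reading: 1.5 percentage points)
- the set-up with the highest share of target in all that became target or isomer of the product, at the outlet or at the end ("none" if the first two lie within 2 percentage points) (ash / alder / elm / none)
- share of target in all that became target or isomer of the product, at the outlet or at the end, ash
- share of target in all that became target or isomer of the product, at the outlet or at the end, alder
- share of target in all that became target or isomer of the product, at the outlet or at the end, elm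
- the stated concentrations are those of everything mixed, before any reaction; amounts are the same in each set-up
- the numbers in the tables scatter with a standard deviation of 1.5 percentage points
- the earlier runs were made in a closed, stirred flask

The isomer of the product never reads above 5%, with a scatter of 1.5 percentage points, so do not lean on a rate read from it; compare the vessels instead. Assume that isomer comes from target, so that the ratio of isomer to target grows with the time target has stood. If target forms at a steady pace in elm, it is on average 2.50 min old at the reading: call this the age of target, half of elm's time. At the outlet of a tank forming target at a steady pace, the age is one residence time. Ash's residence time equals elm's time, so its target is twice as old as elm's, and alder's 25.0 min is ten times elm's age. My own reckoning therefore ranks elm first and alder last, without committing to shares.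

The forecast names elm and gives 76% for ash, 58% for alder and 81% for elm: “In both cases the flask keeps substrate high and avoids long exposure, so elm is at least as good as ash and alder is worst.”

The flasks give elm as best, with 82.2% for ash, 58.8% for alder and 87.7% for elm.

    intermediate A ⇌ intermediate D (K = 0.230, k = 0.110 min⁻¹)
    intermediate B ⇌ intermediate C (K = 2.70, k = 0.380 min⁻¹)
    substrate ⇌ intermediate A (K = 0.560, k = 0.140 min⁻¹)
    substrate → target (k = 0.0810 min⁻¹)
    target ⇌ isomer of the product (K = 1.60, k = 0.0500 min⁻¹)
    intermediate A ⇌ intermediate B (K = 21.0, k = 0.0110 min⁻¹)

Take the ratio of isomer to target from these shares: elm 0.140, ash 0.216, alder 0.702. Ash stands at 1.54 times elm and alder at 5.01 times elm, each below its age factor. Divide elm's simulated isomer by its target and by its age to get 0.0559 min⁻¹. Now read elm at 2.0 min: the age is 1.00 min, the ratio 0.0559, and the expected share 94.7%; the simulated flask gives 95.0%.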